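**Plan**

- Retrosynthesis (flavanone numbering, rings A, B, C): ring C is opened at C3–C4 as an alkene hydroacylation, the formyl C4–H of a benzaldehyde adding across an enol ether C2=C3 that hangs on O1. Then the three ring-A C–C bonds (to the formyl, prenyl and hydroxyethyl carbons), the C2=C3 methylene (ester methylenation) and the O1–C2 ester bond are cut, leaving phloroglucinol and vanillic acid.
- Forward: bis-MOM phloroglucinol is esterified with O-silyl vanillic acid and the ester is methylenated to the 1-arylvinyl aryl ether. Ring A is then filled by three directed ortho-lithiations, the first between the two MOM ethers (C6 chain); after that the two free positions are equivalent, so prenyl (C8) and formyl (C4) need no regiocontrol.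
- Ring C, the only ring made in the route, closes last by rhodium-catalysed enantioselective intramolecular hydroacylation; one acid treatment then removes all four protecting groups.
- Enabling feature: C3 is an unsubstituted CH2 between the carbonyl C4 and the carbinol C2, and C2 carries only H, ring B and O1. Ring C therefore maps onto a 2-(1-arylvinyloxy)benzaldehyde in which C4–H and C2=C3 are held 1,6 across O1–C8a–C4a.
- Stereochemistry: the single stereocentre C2 (S) is created in the key step, when the formyl hydrogen is delivered to one face of C2=C3 on rhodium carrying a chiral bisphosphine; no basic step follows.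

Key step: step 8

Remark: the sense of induction of the bisphosphine in step 8 cannot be assigned in advance. The first analytical run establishes which ligand enantiomer furnishes the (2S)-ketone, and that one is taken.

**Step 1**
Reactants: 1 phloroglucinol
Product: 2 3,5-bis(methoxymethoxy)phenol
Conditions: NaH (2.0 equiv), MOMCl (2.0 equiv), DMF, 0 °C → rt; chromatography
Reagents that add atoms: chloromethyl methyl ether (MOMCl), COCCl
Why: O-alkylation of the phenoxide by the chloromethyl ether (Williamson-type acetal formation) is statistical over three equivalent hydroxyls, so two equivalents should give the bis-ether as main product, separable from mono- and tris-ether, with the mono-ether resubmitted.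

**Step 2**
Reactants: 3 vanillic acid
Product: 5 4-[(tert-butyldimethylsilyl)oxy]-3-methoxybenzoic acid, via bis-silyl compound 4 (not isolated)
Conditions: TBSCl (2.3 equiv), imidazole, DMF, rt; then AcOH/THF/H2O (3:1:1), rt
Reagents that add atoms: tert-butyldimethylsilyl chloride (TBSCl), CC(C)(C)[Si](C)(C)Cl
Why: Silylation of both acidic OH groups is followed by hydrolysis of the much more labile silyl ester under mild aqueous acid, which should leave the aryl silyl ether, a bulky and weakly coordinating group chosen so that ring B is not lithiated later.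

**Step 3**
Reactants: 2 3,5-bis(methoxymethoxy)phenol; 5 4-[(tert-butyldimethylsilyl)oxy]-3-methoxybenzoic acid
Product: 6 3,5-bis(methoxymethoxy)phenyl 4-[(tert-butyldimethylsilyl)oxy]-3-methoxybenzoate
Conditions: DCC, DMAP (cat.), CH2Cl2, 0 °C → rt
Reagents that add atoms: none
Why: Steglich esterification (carbodiimide activation, DMAP acyl transfer) should couple the single free phenol of 2 with acid 5 without touching the acetals or the silyl ether.

**Step 4**
Reactants: 6 3,5-bis(methoxymethoxy)phenyl 4-[(tert-butyldimethylsilyl)oxy]-3-methoxybenzoate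
Product: 7 tert-butyl{4-[1-(3,5-bis(methoxymethoxy)phenoxy)ethenyl]-2-methoxyphenoxy}dimethylsilane
Conditions: Cp2Ti(μ-Cl)(μ-CH2)AlMe2 (Tebbe reagent, toluene solution), pyridine (cat.), THF, –40 °C → rt; aq. NaOH quench; basic alumina
Reagents that add atoms: Tebbe reagent Cp2Ti(μ-Cl)(μ-CH2)AlMe2, C[Al-]1(C)C[Ti](C2C=CC=C2)(C2C=CC=C2)[Cl+]1
Why: Tebbe olefination, in which the titanium methylidene adds [2+2] to the ester carbonyl and cycloreverts to the enol ether, is well established for aryl benzoates and tolerates acetals and silyl ethers.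

**Step 5**
Reactants: 7 tert-butyl{4-[1-(3,5-bis(methoxymethoxy)phenoxy)ethenyl]-2-methoxyphenoxy}dimethylsilane
Product: 10 tert-butyl{2-[4-({1-[4-(tert-butyldimethylsilyloxy)-3-methoxyphenyl]ethenyl}oxy)-2,6-bis(methoxymethoxy)phenyl]ethoxy}dimethylsilane, via aryllithium 8 (not isolated), via lithium alkoxide 9 (not isolated)
Conditions: n-BuLi, TMEDA, THF, –40 → –10 °C; ethylene oxide (THF solution), –10 °C → rt; then TBSCl, imidazole (cat.), DMF, rt
Reagents that add atoms: ethylene oxide, C1CO1; tert-butyldimethylsilyl chloride (TBSCl), CC(C)(C)[Si](C)(C)Cl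
Why: Directed ortho-metalation should occur at the ring-A carbon flanked by the two MOM ethers (two cooperating acetal donors, against one MOM and the weakly basic, hindered enol-ether oxygen elsewhere), the aryllithium opens ethylene oxide and the lithium alkoxide is silylated in the same flask, an enol ether without α-hydrogen not being attacked by alkyllithiums at low temperature.

**Step 6**
Reactants: 10 tert-butyl{2-[4-({1-[4-(tert-butyldimethylsilyloxy)-3-methoxyphenyl]ethenyl}oxy)-2,6-bis(methoxymethoxy)phenyl]ethoxy}dimethylsilane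
Product: 13 tert-butyl{2-[4-({1-[4-(tert-butyldimethylsilyloxy)-3-methoxyphenyl]ethenyl}oxy)-2,6-bis(methoxymethoxy)-3-(3-methylbut-2-en-1-yl)phenyl]ethoxy}dimethylsilane, via aryllithium 11 (not isolated), via arylcopper 12 (not isolated)
Conditions: s-BuLi, TMEDA, THF, –78 °C; CuBr·SMe2, –78 → –40 °C; prenyl bromide, –40 → 0 °C
Reagents that add atoms: prenyl bromide (1-bromo-3-methylbut-2-ene), CC(C)=CCBr
Why: The two remaining ring-A positions are equivalent and each lies between a MOM ether and the enol-ether oxygen, so directed ortho-metalation there, transmetalation to the arylcopper and SN2 allylation at the primary carbon of prenyl bromide should give the linear prenyl arene.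

**Step 7**
Reactants: 13 tert-butyl{2-[4-({1-[4-(tert-butyldimethylsilyloxy)-3-methoxyphenyl]ethenyl}oxy)-2,6-bis(methoxymethoxy)-3-(3-methylbut-2-en-1-yl)phenyl]ethoxy}dimethylsilane
Product: 15 2-({1-[4-(tert-butyldimethylsilyloxy)-3-methoxyphenyl]ethenyl}oxy)-5-[2-(tert-butyldimethylsilyloxy)ethyl]-4,6-bis(methoxymethoxy)-3-(3-methylbut-2-en-1-yl)benzaldehyde, via aryllithium 14 (not isolated)
Conditions: s-BuLi, TMEDA, THF, –78 °C; DMF, –78 → 0 °C; H2O, then pH 7 buffer
Reagents that add atoms: N,N-dimethylformamide (DMF), CN(C)C=O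
Why: The last ring-A hydrogen lies between two oxygens and should be removed by MOM-directed ortho-metalation faster than the benzylic-allylic or ring-B hydrogens, and the aryllithium is formylated by DMF (Bouveault-type aldehyde synthesis), the buffered work-up sparing the enol ether.

**Step 8**
Reactants: 15 2-({1-[4-(tert-butyldimethylsilyloxy)-3-methoxyphenyl]ethenyl}oxy)-5-[2-(tert-butyldimethylsilyloxy)ethyl]-4,6-bis(methoxymethoxy)-3-(3-methylbut-2-en-1-yl)benzaldehyde
Product: 16 (2S)-2-[4-(tert-butyldimethylsilyloxy)-3-methoxyphenyl]-6-[2-(tert-butyldimethylsilyloxy)ethyl]-5,7-bis(methoxymethoxy)-8-(3-methylbut-2-en-1-yl)-2,3-dihydro-4H-chromen-4-one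
Conditions: [Rh(cod)Cl]2 (2.5 mol %), DTBM-SEGPHOS (5.5 mol %) of the handedness that delivers (2S)-16, NaB[3,5-(CF3)2C6H3]4 (5 mol %), 1,4-dioxane (degassed), 60 °C
Reagents that add atoms: none
Why: Proposed new method: A cationic bisphosphine complex of monovalent rhodium is expected to insert into the formyl C–H bond of 15; the hydride of the resulting acyl hydride of trivalent rhodium then adds to C2 of the enol ether while rhodium binds the terminal carbon C3, and C–C reductive elimination from the seven-membered acyl alkyl rhodacycle forms C3–C4. The closest known reaction type is the rhodium-catalysed enantioselective endo-hydroacylation of 1,1-disubstituted alkenes in ortho-allylbenzaldehydes and N-allyl heteroaryl carbaldehydes to six-membered benzo-fused ketones; an enol ether with its oxygen in the tether has not been used in this way. Ring C closes in the 6-endo-trig mode, because the 5-exo alternative would need a tertiary, benzylic, α-oxygenated alkyl rhodium intermediate, which the 1,1-disubstitution disfavours. C2 is the only new stereocentre and is fixed in the hydrometalation, the chiral pocket of the bisphosphine selecting the face of C2=C3 that receives the hydride (catalyst control, as 15 has no stereocentre). The step needs hydroacylation to outrun decarbonylation and β-aryloxy elimination: the two ortho oxygens at C5 and C8a can chelate rhodium and hold the acyl hydride, and O1 is endocyclic in the rhodacycle, so the syn-coplanar Rh–C3–C2–O1 arrangement needed for β-elimination is not reached. The prenyl double bond is trisubstituted and cannot reach the acyl carbon, so it should stay untouched.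

**Step 9**
Reactants: 16 (2S)-2-[4-(tert-butyldimethylsilyloxy)-3-methoxyphenyl]-6-[2-(tert-butyldimethylsilyloxy)ethyl]-5,7-bis(methoxymethoxy)-8-(3-methylbut-2-en-1-yl)-2,3-dihydro-4H-chromen-4-one
Product: 17 laxiflorin, (2S)-5,7-dihydroxy-2-(4-hydroxy-3-methoxyphenyl)-6-(2-hydroxyethyl)-8-(3-methylbut-2-en-1-yl)-2,3-dihydro-4H-chromen-4-one
Conditions: 3 M HCl (aq)/MeOH (1:4), 45 °C
Reagents that add atoms: none
Why: Methanolic HCl should hydrolyse the two aryl MOM acetals and solvolyse the alkyl and the aryl silyl ether in one operation, under conditions of the kind generally used to deprotect prenylated flavanones without cyclisation of the prenyl group or loss of the C2 configuration.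

**Compound list**

1 | phloroglucinol (benzene-1,3,5-triol) | Oc1cc(O)cc(O)c1 | starting material
2 | 3,5-bis(methoxymethoxy)phenol | COCOc1cc(O)cc(OCOC)c1 | intermediate
3 | vanillic acid (4-hydroxy-3-methoxybenzoic acid) | COc1cc(C(=O)O)ccc1O | starting material
4 | tert-butyldimethylsilyl 4-[(tert-butyldimethylsilyl)oxy]-3-methoxybenzoate | COc1cc(C(=O)O[Si](C)(C)C(C)(C)C)ccc1O[Si](C)(C)C(C)(C)C | intermediate
5 | 4-[(tert-butyldimethylsilyl)oxy]-3-methoxybenzoic acid | COc1cc(C(=O)O)ccc1O[Si](C)(C)C(C)(C)C | intermediate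
6 | 3,5-bis(methoxymethoxy)phenyl 4-[(tert-butyldimethylsilyl)oxy]-3-methoxybenzoate | COCOc1cc(OC(=O)c2ccc(O[Si](C)(C)C(C)(C)C)c(OC)c2)cc(OCOC)c1 | intermediate
7 | tert-butyl{4-[1-(3,5-bis(methoxymethoxy)phenoxy)ethenyl]-2-methoxyphenoxy}dimethylsilane | COCOc1cc(OC(=C)c2ccc(O[Si](C)(C)C(C)(C)C)c(OC)c2)cc(OCOC)c1 | intermediate
8 | aryllithium of 7, lithium on the ring-A carbon between the two MOM ethers | [Li]c1c(OCOC)cc(OC(=C)c2ccc(O[Si](C)(C)C(C)(C)C)c(OC)c2)cc1OCOC | intermediate
9 | lithium alkoxide, 7 carrying CH2CH2OLi between the two MOM ethers | [Li]OCCc1c(OCOC)cc(OC(=C)c2ccc(O[Si](C)(C)C(C)(C)C)c(OC)c2)cc1OCOC | intermediate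
10 | tert-butyl{2-[4-({1-[4-(tert-butyldimethylsilyloxy)-3-methoxyphenyl]ethenyl}oxy)-2,6-bis(methoxymethoxy)phenyl]ethoxy}dimethylsilane | CC(C)(C)[Si](C)(C)OCCc1c(OCOC)cc(OC(=C)c2ccc(O[Si](C)(C)C(C)(C)C)c(OC)c2)cc1OCOC | intermediate
11 | aryllithium of 10, lithium between a MOM ether and the enol-ether oxygen | CC(C)(C)[Si](C)(C)OCCc1c(OCOC)c([Li])c(OC(=C)c2ccc(O[Si](C)(C)C(C)(C)C)c(OC)c2)cc1OCOC | intermediate
12 | arylcopper corresponding to 11 | CC(C)(C)[Si](C)(C)OCCc1c(OCOC)c([Cu])c(OC(=C)c2ccc(O[Si](C)(C)C(C)(C)C)c(OC)c2)cc1OCOC | intermediate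
13 | tert-butyl{2-[4-({1-[4-(tert-butyldimethylsilyloxy)-3-methoxyphenyl]ethenyl}oxy)-2,6-bis(methoxymethoxy)-3-(3-methylbut-2-en-1-yl)phenyl]ethoxy}dimethylsilane | CC(C)=CCc1c(OC(=C)c2ccc(O[Si](C)(C)C(C)(C)C)c(OC)c2)cc(OCOC)c(CCO[Si](C)(C)C(C)(C)C)c1OCOC | intermediate
14 | aryllithium of 13, lithium on the last free ring-A carbon | CC(C)=CCc1c(OC(=C)c2ccc(O[Si](C)(C)C(C)(C)C)c(OC)c2)c([Li])c(OCOC)c(CCO[Si](C)(C)C(C)(C)C)c1OCOC | intermediate
15 | 2-({1-[4-(tert-butyldimethylsilyloxy)-3-methoxyphenyl]ethenyl}oxy)-5-[2-(tert-butyldimethylsilyloxy)ethyl]-4,6-bis(methoxymethoxy)-3-(3-methylbut-2-en-1-yl)benzaldehyde | O=Cc1c(OCOC)c(CCO[Si](C)(C)C(C)(C)C)c(OCOC)c(CC=C(C)C)c1OC(=C)c1ccc(O[Si](C)(C)C(C)(C)C)c(OC)c1 | intermediate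
16 | (2S)-2-[4-(tert-butyldimethylsilyloxy)-3-methoxyphenyl]-6-[2-(tert-butyldimethylsilyloxy)ethyl]-5,7-bis(methoxymethoxy)-8-(3-methylbut-2-en-1-yl)-2,3-dihydro-4H-chromen-4-one | COc1cc([C@@H]2CC(=O)c3c(OCOC)c(CCO[Si](C)(C)C(C)(C)C)c(OCOC)c(CC=C(C)C)c3O2)ccc1O[Si](C)(C)C(C)(C)C | intermediate
17 | laxiflorin, (2S)-5,7-dihydroxy-2-(4-hydroxy-3-methoxyphenyl)-6-(2-hydroxyethyl)-8-(3-methylbut-2-en-1-yl)-2,3-dihydro-4H-chromen-4-one | COc1cc([C@@H]2CC(=O)c3c(O)c(CCO)c(O)c(CC=C(C)C)c3O2)ccc1O | target

**Step count and risks**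

Total steps: 9. Longest linear sequence: 8 (steps 1 and 3 to 9).

Steps most likely to fail:

1. Step 8 (proposed new method). The acyl rhodium hydride may lose CO, the alkyl rhodium intermediate may eliminate the aryloxy group, closure may go 5-exo, or the facial discrimination at C2=C3 may be poor. The fallback sets out from aldehyde 15 and uses known chemistry. A thiol-catalysed radical-chain hydroacylation (tert-dodecanethiol cat., di-tert-butyl hyponitrite, dioxane, 60 °C) should close ring C without stereocontrol. The nucleophilic aroyl radical adds 6-endo to the unsubstituted terminus of the electron-rich enol ether and the benzylic α-oxy radical takes hydrogen from the thiol, giving the racemic protected flavanone F1. Kinetic resolution by asymmetric transfer hydrogenation (RuCl(p-cymene)[(R,R)-TsDPEN], HCO2H/Et3N, stopped near half conversion) is then expected to reduce the (2R)-ketone to the cis-(2R,4R)-flavan-4-ol F2. The (2S)-ketone left behind is 16, where the route is rejoined.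

2. Step 7. Deprotonation by the alkyllithium may stray to the prenyl CH2, to ring B or to the vinylic CH2, the last with elimination of the phenoxide; the lithiations of steps 5 and 6 share this hazard in milder form. The fallback sets out from phenol 2, installs every ring-A substituent without deprotonating in the presence of the enol ether, and rejoins at 15:
   - Silylation (TIPSCl, imidazole) gives the triisopropylsilyl ether F3.
   - n-BuLi (lithiation between the MOM ethers, the silyl ether shielding the other positions), ethylene oxide and then TBSCl give the bis-silyl compound F4.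
   - KHF2 in MeOH cleaves only the aryl silyl ether to the phenol F5.
   - NBS (1 equiv, CH2Cl2, –78 °C) brominates one of the two equivalent ortho positions (para blocked) to the bromophenol F6.
   - O-allylation with methyl 2-methylbut-3-en-2-yl carbonate and Pd(PPh3)4 (zerovalent palladium) gives the 1,1-dimethylallyl ether F7.
   - Aromatic Claisen rearrangement (toluene, 110 °C) delivers the prenyl group to the only free ortho carbon, giving the bromo prenyl phenol F8.
   - DCC/DMAP coupling with acid 5 gives the ester F9, and Tebbe methylenation gives the bromo enol ether F10.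
   - Bromine–lithium exchange with t-BuLi at –78 °C, far faster than any deprotonation, followed by DMF, gives 15.

3. Step 9. Protic acid may cyclise the prenyl group onto the C7 hydroxyl, or open and reclose ring C at O1–C2 with loss of configuration, before the aryl silyl ether and the hindered MOM ether are gone. The fallback sets out from 16 and avoids protic acid. HF·pyridine (THF, 0 °C → rt) removes both silyl ethers to give the bis-MOM triol F11. ZnBr2 with n-PrSH (CH2Cl2, 0 °C, short contact) then cleaves the two aryl MOM ethers by thiol capture of the oxocarbenium ion, giving 17.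

**Further compounds**

F1 | step 8 | racemic 2-[4-(tert-butyldimethylsilyloxy)-3-methoxyphenyl]-6-[2-(tert-butyldimethylsilyloxy)ethyl]-5,7-bis(methoxymethoxy)-8-(3-methylbut-2-en-1-yl)-2,3-dihydro-4H-chromen-4-one | COc1cc(C2CC(=O)c3c(OCOC)c(CCO[Si](C)(C)C(C)(C)C)c(OCOC)c(CC=C(C)C)c3O2)ccc1O[Si](C)(C)C(C)(C)C
F2 | step 8 | (2R,4R)-2-[4-(tert-butyldimethylsilyloxy)-3-methoxyphenyl]-6-[2-(tert-butyldimethylsilyloxy)ethyl]-5,7-bis(methoxymethoxy)-8-(3-methylbut-2-en-1-yl)-3,4-dihydro-2H-chromen-4-ol | COc1cc([C@H]2C[C@@H](O)c3c(OCOC)c(CCO[Si](C)(C)C(C)(C)C)c(OCOC)c(CC=C(C)C)c3O2)ccc1O[Si](C)(C)C(C)(C)C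
F3 | step 7 | [3,5-bis(methoxymethoxy)phenoxy]tri(propan-2-yl)silane | COCOc1cc(O[Si](C(C)C)(C(C)C)C(C)C)cc(OCOC)c1
F4 | step 7 | tert-butyl(2-{2,6-bis(methoxymethoxy)-4-[(triisopropylsilyl)oxy]phenyl}ethoxy)dimethylsilane | CC(C)(C)[Si](C)(C)OCCc1c(OCOC)cc(O[Si](C(C)C)(C(C)C)C(C)C)cc1OCOC
F5 | step 7 | 4-{2-[(tert-butyldimethylsilyl)oxy]ethyl}-3,5-bis(methoxymethoxy)phenol | CC(C)(C)[Si](C)(C)OCCc1c(OCOC)cc(O)cc1OCOC
F6 | step 7 | 2-bromo-4-{2-[(tert-butyldimethylsilyl)oxy]ethyl}-3,5-bis(methoxymethoxy)phenol | CC(C)(C)[Si](C)(C)OCCc1c(OCOC)cc(O)c(Br)c1OCOC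
F7 | step 7 | {2-[3-bromo-2,6-bis(methoxymethoxy)-4-(2-methylbut-3-en-2-yloxy)phenyl]ethoxy}(tert-butyl)dimethylsilane | C=CC(C)(C)Oc1cc(OCOC)c(CCO[Si](C)(C)C(C)(C)C)c(OCOC)c1Br
F8 | step 7 | 2-bromo-4-{2-[(tert-butyldimethylsilyl)oxy]ethyl}-3,5-bis(methoxymethoxy)-6-(3-methylbut-2-en-1-yl)phenol | CC(C)=CCc1c(O)c(Br)c(OCOC)c(CCO[Si](C)(C)C(C)(C)C)c1OCOC
F9 | step 7 | 2-bromo-4-{2-[(tert-butyldimethylsilyl)oxy]ethyl}-3,5-bis(methoxymethoxy)-6-(3-methylbut-2-en-1-yl)phenyl 4-[(tert-butyldimethylsilyl)oxy]-3-methoxybenzoate | CC(C)=CCc1c(OC(=O)c2ccc(O[Si](C)(C)C(C)(C)C)c(OC)c2)c(Br)c(OCOC)c(CCO[Si](C)(C)C(C)(C)C)c1OCOC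
F10 | step 7 | bromo analogue of 13, bromine on the ring-A carbon between the enol-ether oxygen and a MOM ether | CC(C)=CCc1c(OC(=C)c2ccc(O[Si](C)(C)C(C)(C)C)c(OC)c2)c(Br)c(OCOC)c(CCO[Si](C)(C)C(C)(C)C)c1OCOC
F11 | step 9 | (2S)-2-(4-hydroxy-3-methoxyphenyl)-6-(2-hydroxyethyl)-5,7-bis(methoxymethoxy)-8-(3-methylbut-2-en-1-yl)-2,3-dihydro-4H-chromen-4-one | COc1cc([C@@H]2CC(=O)c3c(OCOC)c(CCO)c(OCOC)c(CC=C(C)C)c3O2)ccc1O
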